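**Retrosynthetic overview**
1. Target 15 ⇒ dibenzyl ether 14 by one neutral hydrogenolysis.
2. Key step: 14 ⇒ open-chain acid 9 + 3-(benzyloxy)benzyne by an anionic [4+2] aryne annulation, which makes C4–C4a and C1–C8a in one flask and sets C4 on the quench.
3. 9 ⇒ ketone 5 by catalytic asymmetric allylboration (sets C3), then cleavage of the allyl group to the C1 carboxyl.
4. 5 ⇒ triacetic acid lactone benzyl ether + methyl benzoate by lateral acylation.
5. Ring order: pyranone ring (bought), benzene ring (bought, used as aryne), cyclohexanone ring last. No aldol ring closure and no aryl-metal addition to a tetralone ketone is used.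

Assumption: (R)-3,3'-dibromo-BINOL is taken to deliver allyl to the Re face of ketone 5, as it does for aryl alkyl ketones; if the sense proves opposite, the (S)-catalyst is used.

**Step 1**
Reactants: 1 4-hydroxy-6-methyl-2H-pyran-2-one (triacetic acid lactone)
Product: 2 4-(benzyloxy)-6-methyl-2H-pyran-2-one
Conditions: BnBr (1.1 equiv), K2CO3 (1.5 equiv), DMF, rt
Reagents that add atoms: benzyl bromide (BrCc1ccccc1)
Why: Williamson O-alkylation of the vinylogous acid at O4 in a polar aprotic solvent masks the acidic OH as an ether that later falls off by hydrogenolysis; no stereocentre is involved.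

**Step 2**
Reactants: 2 4-(benzyloxy)-6-methyl-2H-pyran-2-one; 3 methyl benzoate
Product: 5 4-(benzyloxy)-6-(2-oxo-2-phenylethyl)-2H-pyran-2-one, via lithium dienolate 4 (not isolated)
Conditions: LiN(SiMe3)2 (2.2 equiv), THF, −78 °C; then 3, −78 → −20 °C; 1 M HCl quench
Reagents that add atoms: none
Why: Lateral (vinylogous) deprotonation of the 6-methyl group gives dienolate 4, which undergoes Claisen-type C-acylation at the exocyclic carbon, two equivalents of base being used because the product is more acidic than 2; no stereocentre is involved.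

**Step 3**
Reactants: 5 4-(benzyloxy)-6-(2-oxo-2-phenylethyl)-2H-pyran-2-one
Product: 6 4-(benzyloxy)-6-[(2S)-2-hydroxy-2-phenylpent-4-en-1-yl]-2H-pyran-2-one
Conditions: diisopropyl allylboronate (1.5 equiv), (R)-3,3'-dibromo-BINOL (15 mol%), PhCF3/PhMe 3:1, −35 °C; aqueous work-up
Reagents that add atoms: diisopropyl allylboronate (C=CCB(OC(C)C)OC(C)C)
Why: Chiral-diol-catalysed asymmetric allylboration of an aryl ketone runs through a closed chair transition state on the BINOL-bound boronate, tells phenyl from the CH2-pyranone arm and delivers allyl to the Re face, which sets the tertiary carbinol as (S), while the non-basic reagent leaves the acidic CH2 alone.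

**Step 4**
Reactants: 6 4-(benzyloxy)-6-[(2S)-2-hydroxy-2-phenylpent-4-en-1-yl]-2H-pyran-2-one
Product: 8 (3R)-4-[4-(benzyloxy)-2-oxo-2H-pyran-6-yl]-3-hydroxy-3-phenylbutanal, via vicinal diol 7 (not isolated)
Conditions: OsO4 (2 mol%), NaIO4 (4 equiv), 2,6-lutidine (2 equiv), dioxane/H2O 3:1, rt
Reagents that add atoms: osmium tetroxide (O=[Os](=O)(=O)=O)
Why: Lemieux–Johnson cleavage, in which OsO4 dihydroxylates only the electron-rich terminal alkene to diol 7 and NaIO4 cleaves it to the aldehyde under lutidine buffering; the carbinol centre is untouched and its descriptor changes to (R) by priority only.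

**Step 5**
Reactants: 8 (3R)-4-[4-(benzyloxy)-2-oxo-2H-pyran-6-yl]-3-hydroxy-3-phenylbutanal
Product: 9 (3R)-4-[4-(benzyloxy)-2-oxo-2H-pyran-6-yl]-3-hydroxy-3-phenylbutanoic acid
Conditions: NaClO2, NaH2PO4, 2-methyl-2-butene, t-BuOH/H2O, 0 °C → rt
Reagents that add atoms: sodium chlorite ([Na+].[O-]Cl=O)
Why: Pinnick oxidation turns the aldehyde into the acid under buffered, non-basic conditions that spare the tertiary β-hydroxy group, the benzyl ether and the pyranone; no stereocentre is touched.

**Step 6**
Reactants: 9 (3R)-4-[4-(benzyloxy)-2-oxo-2H-pyran-6-yl]-3-hydroxy-3-phenylbutanoic acid; 10 1-(benzyloxy)-3-bromobenzene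
Product: 14 (3S,4S)-8-(benzyloxy)-4-[4-(benzyloxy)-2-oxo-2H-pyran-6-yl]-3-hydroxy-3-phenyl-3,4-dihydronaphthalen-1(2H)-one, via trilithium trianion 11 (not isolated), via 3-(benzyloxy)benzyne 12 (not isolated), via tetralithium diolate 13 (not isolated)
Conditions: lithium 2,2,6,6-tetramethylpiperidide (3.1 equiv), THF, −78 °C; then 10 (1.3 equiv) and more lithium 2,2,6,6-tetramethylpiperidide (2.5 equiv), −78 → −40 °C; AcOH in THF, −78 °C
Reagents that add atoms: none
Why: Proposed new method: an anionic [4+2] aryne annulation in which the pyranone-stabilised C4 carbanion of trianion 11 (elimination-proof because the C3 oxygen is an oxide, and retro-aldol-resistant because the only nucleofuge would be a carboxylate dianion) adds to aryne 12 at the carbon meta to OBn, the aryllithium so formed ortho to OBn closes through a six-membered transition state on the enolisation-resistant lithium carboxylate to give diolate 13 (which masks the C1 ketone until work-up), excess base re-forms the exocyclic C4 dienolate with the C3 phenyl pushed axial by allylic strain, and the cold AcOH quench protonates C4 on the face opposite that phenyl (syn to the C3 oxygen), setting C4 as (S) while C3 (from step 3) is untouched; the closest known reaction types are aryne–enolate annulations run with lithium amide bases and the Parham cycliacylation of aryllithiums onto lithium carboxylates.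

**Step 7**
Reactants: 14 (3S,4S)-8-(benzyloxy)-4-[4-(benzyloxy)-2-oxo-2H-pyran-6-yl]-3-hydroxy-3-phenyl-3,4-dihydronaphthalen-1(2H)-one
Product: 15 (3S,4S)-3,8-dihydroxy-4-(4-hydroxy-2-oxo-2H-pyran-6-yl)-3-phenyl-3,4-dihydronaphthalen-1(2H)-one
Conditions: H2 (1 atm), Pd/C (10 wt%), EtOAc, rt, stopped after 2 equiv H2
Reagents that add atoms: none
Why: Hydrogenolysis of the aryl benzyl ether and the vinylogous benzyl ester over Pd/C under neutral conditions frees both hydroxyls, while the tertiary benzylic alcohol (which needs acid to cleave), the aryl ketone and the non-basic C4 centre are left untouched.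

**Compound list**
1 | 4-hydroxy-6-methyl-2H-pyran-2-one | Cc1cc(O)cc(=O)o1 | starting material
2 | 4-(benzyloxy)-6-methyl-2H-pyran-2-one | Cc1cc(OCc2ccccc2)cc(=O)o1 | intermediate
3 | methyl benzoate | COC(=O)c1ccccc1 | starting material
4 | lithium 4-(benzyloxy)-6-methylidene-6H-pyran-2-olate (lithium dienolate of 2, formed in the flask) | [Li+].[O-]C1=CC(OCc2ccccc2)=CC(=C)O1 | intermediate
5 | 4-(benzyloxy)-6-(2-oxo-2-phenylethyl)-2H-pyran-2-one | O=C(Cc1cc(OCc2ccccc2)cc(=O)o1)c1ccccc1 | intermediate
6 | 4-(benzyloxy)-6-[(2S)-2-hydroxy-2-phenylpent-4-en-1-yl]-2H-pyran-2-one | C=CC[C@@](O)(c1ccccc1)Cc1cc(OCc2ccccc2)cc(=O)o1 | intermediate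
7 | 4-(benzyloxy)-6-[(2S)-2,4,5-trihydroxy-2-phenylpentyl]-2H-pyran-2-one (both C4 epimers, formed in the flask) | OCC(O)C[C@@](O)(c1ccccc1)Cc1cc(OCc2ccccc2)cc(=O)o1 | intermediate
8 | (3R)-4-[4-(benzyloxy)-2-oxo-2H-pyran-6-yl]-3-hydroxy-3-phenylbutanal | O=CC[C@@](O)(c1ccccc1)Cc1cc(OCc2ccccc2)cc(=O)o1 | intermediate
9 | (3R)-4-[4-(benzyloxy)-2-oxo-2H-pyran-6-yl]-3-hydroxy-3-phenylbutanoic acid | OC(=O)C[C@@](O)(c1ccccc1)Cc1cc(OCc2ccccc2)cc(=O)o1 | intermediate
10 | 1-(benzyloxy)-3-bromobenzene | Brc1cccc(OCc2ccccc2)c1 | starting material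
11 | trilithium salt of 9: carboxylate, C3 alkoxide and C4 carbanion drawn as the pyranolate dienolate, carbinol configuration as in 9 (formed in the flask) | [Li+].[Li+].[Li+].[O-]C(=O)C[C@@]([O-])(c1ccccc1)C=C1C=C(OCc2ccccc2)C=C([O-])O1 | intermediate
12 | 3-(benzyloxy)benzyne (1-(benzyloxy)-2,3-didehydrobenzene, formed in the flask) | C1#CC(OCc2ccccc2)=CC=C1 | intermediate
13 | tetralithium salt of the cyclised product: C1 gem-diolate, C3 alkoxide and exocyclic C4 dienolate, C3 configuration as in 14 (formed in the flask) | [Li+].[Li+].[Li+].[Li+].[O-]C1([O-])C[C@@]([O-])(c2ccccc2)C(=C3C=C(OCc4ccccc4)C=C([O-])O3)c2cccc(OCc3ccccc3)c12 | intermediate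
14 | (3S,4S)-8-(benzyloxy)-4-[4-(benzyloxy)-2-oxo-2H-pyran-6-yl]-3-hydroxy-3-phenyl-3,4-dihydronaphthalen-1(2H)-one | O=C1C[C@@](O)(c2ccccc2)[C@@H](c2cc(OCc3ccccc3)cc(=O)o2)c2cccc(OCc3ccccc3)c21 | intermediate
15 | (3S,4S)-3,8-dihydroxy-4-(4-hydroxy-2-oxo-2H-pyran-6-yl)-3-phenyl-3,4-dihydronaphthalen-1(2H)-one | O=C1C[C@@](O)(c2ccccc2)[C@@H](c2cc(O)cc(=O)o2)c2cccc(O)c21 | target

**Totals**
Total step count: 7. Longest linear sequence: 7 steps (1 → 15).

**Steps most likely to fail, with fallbacks**

Step 6 (aryne annulation) is the greatest risk. The alkoxide or carboxylate may arylate at oxygen, the aryllithium may be protonated by the amine before it closes, and the C4 protonation may be poorly selective. The fallback makes the two aryl bonds one after the other without an aryne; it sets out from 9 and comes back at 14. Acid 9 is coupled with MeNHOMe·HCl (EDC, N-methylmorpholine, CH2Cl2) to the Weinreb amide (3R)-4-[4-(benzyloxy)-2-oxo-2H-pyran-6-yl]-3-hydroxy-N-methoxy-N-methyl-3-phenylbutanamide F1. F1 is first deprotonated at OH and C4 with LiN(SiMe3)2 (2.1 equiv, THF, −78 °C) and then acylates [2-(benzyloxy)-6-fluorophenyl]lithium F2, made from 1-(benzyloxy)-3-fluorobenzene and n-BuLi and kept below −70 °C so that it does not lose LiF. After an aqueous NH4Cl quench this gives the ortho-fluoroaryl ketone (3R)-1-[2-(benzyloxy)-6-fluorophenyl]-4-[4-(benzyloxy)-2-oxo-2H-pyran-6-yl]-3-hydroxy-3-phenylbutan-1-one F3. LiN(SiMe3)2 (2.2 equiv, THF, −78 → −20 °C) then closes the cyclohexanone ring by intramolecular SNAr of the C4 carbanion on the ketone-activated C–F carbon, and the same cold AcOH quench gives 14.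

Step 3 (asymmetric allylboration) may be slow or poorly selective on this ketone, whose alkyl arm is a bulky, acidic CH2-pyranone. The fallback gives up catalyst control and resolves instead; it sets out from 5 and comes back at 6. Ketone 5 is allylated in a Barbier reaction (indium powder, allyl bromide, THF/H2O, rt), which tolerates the acidic CH2. The racemate, that is 6 together with its enantiomer 4-(benzyloxy)-6-[(2R)-2-hydroxy-2-phenylpent-4-en-1-yl]-2H-pyran-2-one F4, is separated by preparative chromatography on a chiral stationary phase, and the (S)-enantiomer re-enters as 6.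

Step 7 (global hydrogenolysis) may over-reduce the pyranone C=C or the aryl ketone, or cleave the tertiary benzylic C–O bond. The fallback removes both benzyl groups without hydrogen; it sets out from 14 and comes back at 15. BCl3 with pentamethylbenzene as benzyl-cation scavenger (CH2Cl2, −78 °C, short contact, cold MeOH quench) dealkylates both ethers, which are unusually labile because one is peri to the ketone and the other is a vinylogous ester. No new compound is made on the way (F0).

**Further compounds**
F1 | step 6 | (3R)-4-[4-(benzyloxy)-2-oxo-2H-pyran-6-yl]-3-hydroxy-N-methoxy-N-methyl-3-phenylbutanamide | CON(C)C(=O)C[C@@](O)(c1ccccc1)Cc1cc(OCc2ccccc2)cc(=O)o1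
F2 | step 6 | [2-(benzyloxy)-6-fluorophenyl]lithium | [Li]c1c(F)cccc1OCc1ccccc1
F3 | step 6 | (3R)-1-[2-(benzyloxy)-6-fluorophenyl]-4-[4-(benzyloxy)-2-oxo-2H-pyran-6-yl]-3-hydroxy-3-phenylbutan-1-one | O=C(C[C@@](O)(c1ccccc1)Cc1cc(OCc2ccccc2)cc(=O)o1)c1c(F)cccc1OCc1ccccc1
F4 | step 3 | 4-(benzyloxy)-6-[(2R)-2-hydroxy-2-phenylpent-4-en-1-yl]-2H-pyran-2-one | C=CC[C@](O)(c1ccccc1)Cc1cc(OCc2ccccc2)cc(=O)o1
F0 | step 7 | none | none
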